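the same everywhere: G 17 mM

| charge | J | remark | time |
|---|---|---|---|
| delta | 18 mM | run made earlier |  |
| epsilon | 28 mM | run made earlier |  |
| zeta | 59 mM | run made earlier |  |
| east | 15.0 mM |  | 30 min |
| north-west | 30.0 mM |  | 30 min |
| south-east | 60.0 mM |  | 30 min |

| delta: time / min | delta: E / % | epsilon: time / min | epsilon: E / % | zeta: time / min | zeta: E / % |
|---|---|---|---|---|---|
| 6.00 | 16.6 | 2.50 | 20.8 | 6.00 | 4.1 |
| 12.0 | 11.4 | 8.00 | 11.6 | 12.0 | 0 |
| 20.0 | 8.6 | 15.0 | 4.1 | 20.0 | 0.1 |
| 25.0 | 4.6 | 20.0 | 3.8 | 25.0 | 0.2 |
| 30.0 | 4.7 | 30.0 | 1.0 | 30.0 | 0 |

(readings scatter by 1 percentage point)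
- "hardly changes" means that all values lie within two and a half points (for a concentration: within two and a half percent of the largest)
- amount of E at the end, in percent of the G charged for east, north-west, south-east, in this order
- how that number moves from the first to the last of them (rises all the way / falls all the way / falls, then rises / hardly changes / rises, then falls)

- At early times you see none of the rise of E: epsilon already reads 20.8% at 2.50 min, and each later epsilon reading is lower.
- So take the tail. Counting J as a fraction of the G charge, delta holds 1.06 and epsilon 1.65. Integrating a pseudo-first-order fall between first and last reading gives a tail rate, the logarithm of their ratio over the time between: 0.0526 min⁻¹ in delta, 0.110 min⁻¹ in epsilon.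
- A line through these two readings reaches zero at 0.524. Call its slope the surplus slope, the tail rate per unit of J charge above that point: 0.0982 min⁻¹.
- Next rung: for zeta the slope gives 0.289 min⁻¹, a half-life of 2.40 min, shorter than epsilon's 6.30 min and delta's 13.2 min.
- Last rung: the clock itself, 30 min. Delta and epsilon, run back to zero time, average 25.1%. From that start zeta should read 4.43% at 6.00 min; it reads 4.1%, a reading the line was not built on.
- My reckoning for the end: 8.71% in east, 0.647% in north-west, and 0.00357% in south-east.
- The forecast says 6.5%, 0.8%, 0%, lower than mine for east, and falls all the way: “The end amount of E therefore falls all the way.”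

    2 G → L (k = 11.0 L mol⁻¹ min⁻¹)
    G + J → E + D (k = 13.0 L mol⁻¹ min⁻¹)
    J + E → X + D (k = 20.0 L mol⁻¹ min⁻¹)

- The flask gives 7.65%, 0.840%, 0%: falls all the way. Between 15.0 min and 30.0 min, E in east falls at 0.0297 min⁻¹, where the surplus slope gave 0.0352 min⁻¹; in north-west it falls at 0.112 min⁻¹, where the slope gave 0.122 min⁻¹. The forecast's 6.5% for east would fail if the reaction of 2 G to L were taken away, since that reaction is a part of the reason E ends low in east. Without it, the east run ends at 29.1% of E instead of 7.65%.

(Readings and results were generated by integration with constants of no real substance; noise was put on by code.)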